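The readings stem from a simulated flask from invented constants, noise included.

The constants of this flask are hidden, but one of them can be read off the earlier runs, and two chemists disagree on whether that one is what counts.

| setting | larch | ash | birch | amber | blue |
|---|---|---|---|---|---|
| starting material | 0.020 M | 0.020 M | 0.020 M | 0.020 M | 0.020 M |
| partner | 0.022 M | 0.037 M | 0.051 M | 0.0260 M | 0.0520 M |
| protic impurity | 10 mM | 10 mM | 10 mM | 10.0 mM | 10.0 mM |
| remark | run made earlier | run made earlier | run made earlier |  |  |
| time |  |  |  | 4.0 min | 4.0 min |

| run | time / min | open intermediate / % | target / % | starting material / % | over-reaction product / % |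
|---|---|---|---|---|---|
| larch | 0.250 | 4.1 | 0.3 | 96.3 | 0 |
| larch | 0.417 | 5.0 | 0.6 | 95.9 | 0.3 |
| larch | 0.833 | 9.3 | 0 | 90.5 | 0 |
| larch | 1.33 | 14.8 | 0 | 84.7 | 0 |
| larch | 3.00 | 28.6 | 0.3 | 68.7 | 1.9 |
| ash | 0.250 | 3.0 | 0 | 96.2 | 0 |
| ash | 0.667 | 7.9 | 0 | 91.6 | 0.5 |
| ash | 1.33 | 15.2 | 1.3 | 84.7 | 0.2 |
| ash | 2.00 | 20.4 | 0.8 | 77.5 | 0.6 |
| ash | 3.00 | 27.4 | 1.7 | 68.2 | 2.4 |
| birch | 0.500 | 6.2 | 0.3 | 94.0 | 0.1 |
| birch | 1.00 | 12.0 | 1.0 | 87.8 | 0 |
| birch | 1.50 | 16.3 | 0.2 | 83.1 | 1.9 |
| birch | 2.50 | 22.6 | 1.6 | 72.3 | 2.5 |
| birch | 3.00 | 25.1 | 2.7 | 68.6 | 3.5 |

(scatter of a reading: 0.5 percentage points)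

- the earlier runs were read with a standard deviation of 0.5 percentage points

* which of these there is most of at the end, counted by the starting material in it, amber (target / over-reaction product / open intermediate / starting material)
* which of these there is most of at the end, counted by the starting material in it, blue (target / over-reaction product / open intermediate / starting material)
* the largest of these amounts at the end, in percent of the starting material charged, amber
* the largest of these amounts at the end, in percent of the starting material charged, blue

The first chemist reads a clock. At 3.00 min starting material stands at 68.7% in larch, 68.2% in ash and 68.6% in birch, while partner runs from 1.10 to 2.55 times the starting charge. So he takes the loss as first order and zero order in partner, with a rate constant of 0.126 min⁻¹. At 4.0 min he counts 0.504 turnovers, the turnover count being the rate constant times the time. The fraction left is the exponential of minus that count, here 60.4%. On a first-order loss, a count under 0.693 leaves more starting material than everything else together, and he puts that mark at 5.50 min, later than the asked time.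

The second chemist says partner sets the flask. From larch to birch, partner rose 2.32 times, and target plus over-reaction product at 3.00 min went from 2.20% to 6.20%. Scaling with partner and the square of time, she expects that sum at 4.62% in amber and 11.2% in blue. With twice amber's partner, she argues, blue's largest amount must sit lower.

The forecast stands with the clock, calling the loss “first order and independent of partner”: starting material at 60.2% in amber and starting material at 60.2% in blue, just under his 60.4%.

The flask gives starting material at 61.0% in amber and starting material at 61.0% in blue, so the clock wins. Her ground comes late: at 40.0 min amber leads with open intermediate at 57.1%, blue with over-reaction product at 55.5%.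

    2 second intermediate → homo product (k = 0.110 M⁻¹ s⁻¹)
    starting material ⇌ open intermediate (K = 13.0, k = 0.00210 s⁻¹)
    partner + protic impurity → quenched reagent (k = 0.930 M⁻¹ s⁻¹)
    open intermediate + second intermediate → target (k = 0.130 M⁻¹ s⁻¹)
    target → over-reaction product (k = 0.0250 s⁻¹)
    partner → second intermediate (k = 0.00570 s⁻¹)

The count reckoned from the readings for blue was 0.504 turnovers. At 1.28 min the half-life of blue's starting material, by the forward rate of its step to open intermediate alone, was 5.5 min, longer than the 4.0 min of reading. Blue read at 10 min counts 1.26 turnovers, past the mark, and the exponential gives 28.4% left; that flask holds 30.1% starting material and leads with open intermediate at 39.4%.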